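The 2-hydroxy-1,4-benzoquinone ring is assembled last, at its final oxidation level, by disconnecting it between C2 (hydroxyl-bearing) and C3 (side-chain-bearing). The vicinal pair C1/C2 maps onto oxalyl chloride; C3–C6, with the methoxy group already on C5 and the complete monocyclofarnesyl chain on C3, map onto a 2-siloxy-3-methoxybuta-1,3-diene. In one operation the free methylene terminus (future C6) is acylated, the silyl enol ether carbon attacks the pendant acid chloride to close the six-membered ring, and enolisation delivers the hydroxyquinone. The step exploits the two vicinal oxygenated carbon pairs of the quinone ring, C1/C2 and C4/C5. The single stereocentre comes from (S)-α-ionone.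

Key step: step 7

Ring locants used throughout: C1(=O), C2(OH), C3(side chain), C4(=O), C5(OMe), C6(H).
Assumption: (S)-(−)-α-ionone (1) is taken as purchasable in high enantiomeric purity; only the racemate would call for a prior resolution.

Step 1
Reactants: 1 (3E)-4-[(1S)-2,6,6-trimethylcyclohex-2-en-1-yl]but-3-en-2-one ((S)-α-ionone)
Product: 3 4-[(1S)-2,6,6-trimethylcyclohex-2-en-1-yl]butan-2-one ((S)-dihydro-α-ionone), via triethylsilyl enol ether 2 (not isolated)
Conditions: Et3SiH (1.1 equiv), RhCl(PPh3)3 (0.5 mol %), benzene, 50 °C; then K2CO3, MeOH, rt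
Reagents that add atoms: none
Why: Rhodium-catalysed 1,4-hydrosilylation of the enone (conjugate reduction) followed by methanolysis of silyl enol ether 2 should reduce only the conjugated C=C, leaving the trisubstituted ring alkene and the existing (S) centre untouched under these neutral conditions.

Step 2
Reactants: 3 (S)-dihydro-α-ionone; 4 triethyl phosphonoacetate
Product: 6 ethyl (2E)-3-methyl-5-[(1S)-2,6,6-trimethylcyclohex-2-en-1-yl]pent-2-enoate, via sodium phosphonate 5 (not isolated)
Conditions: 4 (1.5 equiv), NaH, THF, 0 °C; then 3, reflux; chromatographic removal of the minor (2Z) isomer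
Reagents that add atoms: triethyl phosphonoacetate, CCOC(=O)CP(=O)(OCC)OCC
Why: Horner–Wadsworth–Emmons olefination of the methyl ketone should favour the (2E) ester, in which the ester is trans to the larger alkyl chain, through reversible adduct formation; the minor (2Z) isomer is removed by chromatography.

Step 3
Reactants: 6 ethyl (2E)-ester
Product: 7 (2E)-3-methyl-5-[(1S)-2,6,6-trimethylcyclohex-2-en-1-yl]pent-2-en-1-ol
Conditions: iBu2AlH (2.3 equiv), CH2Cl2, −78 → 0 °C; aq. potassium sodium tartrate work-up
Reagents that add atoms: none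
Why: iBu2AlH reduces the conjugated ester by 1,2-hydride delivery to the allylic alcohol (ester reduction) without touching either alkene or the double-bond geometry.

Step 4
Reactants: 7 (2E)-allylic alcohol
Product: 8 (6S)-6-[(3E)-5-bromo-3-methylpent-3-en-1-yl]-1,5,5-trimethylcyclohex-1-ene
Conditions: CBr4, PPh3, CH2Cl2, 0 °C; used at once
Reagents that add atoms: carbon tetrabromide, BrC(Br)(Br)Br
Why: The Appel reaction replaces the primary allylic hydroxyl by SN2 displacement of the alkoxyphosphonium under neutral conditions, so neither allylic transposition nor acid-induced migration of the ring alkene is expected.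

Step 5
Reactants: 8 allylic bromide; 9 3,3-dimethoxybutan-2-one
Product: 11 (6E)-2,2-dimethoxy-7-methyl-9-[(1S)-2,6,6-trimethylcyclohex-2-en-1-yl]non-6-en-3-one, via lithium enolate 10 (not isolated)
Conditions: 9 (1.5 equiv), LiN(iPr)2 (1.45 equiv), THF, −78 °C; then 8, DMPU, −78 → 0 °C
Reagents that add atoms: 3,3-dimethoxybutan-2-one, CC(=O)C(C)(OC)OC
Why: Kinetic enolate alkylation: 9 has a single enolisable position (the acetyl methyl), and its lithium enolate should displace the primary allylic bromide by SN2 with retention of the E geometry, the excess of enolate limiting dialkylation.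

Step 6
Reactants: 11 keto ketal
Product: 13 tert-butyl{[(3Z,6E)-2-methoxy-7-methyl-9-[(1S)-2,6,6-trimethylcyclohex-2-en-1-yl]nona-1,3,6-trien-3-yl]oxy}dimethylsilane, via silyl enol ether 12 (not isolated)
Conditions: TBSOTf (1.1 equiv), iPr2NEt (3 equiv), CH2Cl2, −78 → 0 °C; then TMSOTf (1.2 equiv), 0 °C → rt; rapid filtration through Et3N-deactivated basic alumina, used crude
Reagents that add atoms: tert-butyldimethylsilyl triflate, CC(C)(C)[Si](C)(C)OS(=O)(=O)C(F)(F)F
Why: Soft enolisation with silyl triflate and amine should give the Z silyl enol ether 12 of the only enolisable methylene; TMSOTf then ionises the ketal to a methoxy-stabilised 2-siloxyallyl cation and the amine removes a proton from its methyl group, the known conversion of a dimethyl ketal into a methyl enol ether.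

Step 7
Reactants: 13 siloxy methoxy diene; 14 oxalyl chloride
Product: 17 2-hydroxy-5-methoxy-3-[(2E)-3-methyl-5-[(1S)-2,6,6-trimethylcyclohex-2-en-1-yl]pent-2-en-1-yl]cyclohexa-2,5-diene-1,4-dione (CNP0018448.1), via acid chloride 15 (not isolated), via triketone 16 (not isolated)
Conditions: (COCl)2 (1.0 equiv), 2,6-di-tert-butyl-4-methylpyridine (1.2 equiv), CH2Cl2 (high dilution), slow addition of 13 at −78 °C, then → rt; dilute aq. HCl work-up
Reagents that add atoms: oxalyl chloride, ClC(=O)C(=O)Cl
Why: Proposed new method: oxalyl chloride should first C-acylate the unsubstituted methylene terminus of the methyl enol ether (a known acylation of enol ethers), and loss of HCl to the hindered base gives the (3E) vinylogous ester 15, whose acid chloride lies cis to the silyl enol ether; the enol ether carbon (future C3) then attacks the acid chloride carbonyl (future C2), chloride removes the silyl group, and triketone 16 enolises to the 2-hydroxy-1,4-quinone. The closest known reactions are the one-pot cyclisations of bis(silyl enol ethers) with oxalyl chloride and the C-acylation of silyl enol ethers by acid chlorides. The six-membered ring closes in a 6-(enolendo)-exo-trig mode. No new stereocentre survives, since the sp3 centre of 16 is lost on enolisation and the remote (S) centre is not touched. The step needs the first acylation at the methylene terminus and C- rather than O-acylation in the closure: the first is secured by the unhindered terminus and its methoxy-stabilised cation against the TBS-shielded trisubstituted terminus, the second by the carbon nucleophilicity of silyl enol ethers towards acid chlorides, and the place of the methoxy group is already fixed in 13.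

Compound list
1 | (3E)-4-[(1S)-2,6,6-trimethylcyclohex-2-en-1-yl]but-3-en-2-one ((S)-α-ionone) | CC(=O)/C=C/[C@@H]1C(C)=CCCC1(C)C | starting material
2 | triethyl({4-[(1S)-2,6,6-trimethylcyclohex-2-en-1-yl]but-2-en-2-yl}oxy)silane | CC(O[Si](CC)(CC)CC)=CC[C@@H]1C(C)=CCCC1(C)C | intermediate
3 | 4-[(1S)-2,6,6-trimethylcyclohex-2-en-1-yl]butan-2-one | CC(=O)CC[C@@H]1C(C)=CCCC1(C)C | intermediate
4 | triethyl phosphonoacetate | CCOC(=O)CP(=O)(OCC)OCC | starting material
5 | sodium salt of triethyl phosphonoacetate | [Na+].CCOC(=O)[CH-]P(=O)(OCC)OCC | intermediate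
6 | ethyl (2E)-3-methyl-5-[(1S)-2,6,6-trimethylcyclohex-2-en-1-yl]pent-2-enoate | CCOC(=O)/C=C(\C)CC[C@@H]1C(C)=CCCC1(C)C | intermediate
7 | (2E)-3-methyl-5-[(1S)-2,6,6-trimethylcyclohex-2-en-1-yl]pent-2-en-1-ol | OC/C=C(\C)CC[C@@H]1C(C)=CCCC1(C)C | intermediate
8 | (6S)-6-[(3E)-5-bromo-3-methylpent-3-en-1-yl]-1,5,5-trimethylcyclohex-1-ene | BrC/C=C(\C)CC[C@@H]1C(C)=CCCC1(C)C | intermediate
9 | 3,3-dimethoxybutan-2-one | CC(=O)C(C)(OC)OC | starting material
10 | lithium 3,3-dimethoxybut-1-en-2-olate | [Li+].[O-]C(=C)C(C)(OC)OC | intermediate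
11 | (6E)-2,2-dimethoxy-7-methyl-9-[(1S)-2,6,6-trimethylcyclohex-2-en-1-yl]non-6-en-3-one | CC(OC)(OC)C(=O)CC/C=C(\C)CC[C@@H]1C(C)=CCCC1(C)C | intermediate
12 | tert-butyl{[(3Z,6E)-2,2-dimethoxy-7-methyl-9-[(1S)-2,6,6-trimethylcyclohex-2-en-1-yl]nona-3,6-dien-3-yl]oxy}dimethylsilane | CC(OC)(OC)/C(O[Si](C)(C)C(C)(C)C)=C/C/C=C(\C)CC[C@@H]1C(C)=CCCC1(C)C | intermediate
13 | tert-butyl{[(3Z,6E)-2-methoxy-7-methyl-9-[(1S)-2,6,6-trimethylcyclohex-2-en-1-yl]nona-1,3,6-trien-3-yl]oxy}dimethylsilane | C=C(OC)/C(O[Si](C)(C)C(C)(C)C)=C/C/C=C(\C)CC[C@@H]1C(C)=CCCC1(C)C | intermediate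
14 | oxalyl chloride | ClC(=O)C(=O)Cl | starting material
15 | (3E,5Z,8E)-5-[(tert-butyldimethylsilyl)oxy]-4-methoxy-9-methyl-2-oxo-11-[(1S)-2,6,6-trimethylcyclohex-2-en-1-yl]undeca-3,5,8-trienoyl chloride | ClC(=O)C(=O)/C=C(OC)\C(O[Si](C)(C)C(C)(C)C)=C\C/C=C(\C)CC[C@@H]1C(C)=CCCC1(C)C | intermediate
16 | 5-methoxy-3-[(2E)-3-methyl-5-[(1S)-2,6,6-trimethylcyclohex-2-en-1-yl]pent-2-en-1-yl]cyclohex-5-ene-1,2,4-trione | O=C1C(=O)C=C(OC)C(=O)C1C/C=C(\C)CC[C@@H]2C(C)=CCCC2(C)C | intermediate
17 | 2-hydroxy-5-methoxy-3-[(2E)-3-methyl-5-[(1S)-2,6,6-trimethylcyclohex-2-en-1-yl]pent-2-en-1-yl]cyclohexa-2,5-diene-1,4-dione (CNP0018448.1) | COC1=CC(=O)C(O)=C(C/C=C(\C)CC[C@@H]2C(C)=CCCC2(C)C)C1=O | target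

Total step count: 7.
Longest linear sequence: 7 steps (1 → 17); 4, 9 and 14 are purchased.

Steps most likely to fail

1. Step 7 (Proposed new method). What may go wrong: the first acylation may take place at the silyl enol ether terminus, acid chloride 15 may react between molecules or close through oxygen instead of carbon, the silyl enol ether may be lost to acid before closure, or the hydroxyquinone may be chlorinated by unconsumed oxalyl chloride. Fallback (known chemistry, stepwise): setting out from 13, C-acylation of the methylene terminus with methyl chlorooxoacetate (pyridine, CH2Cl2, 0 °C), the documented acylation of enol ethers by oxalic monoester chlorides, followed by cleavage of the silyl enol ether with AcOH-buffered Bu4NF (THF, 0 °C), should give methyl (3E,8E)-4-methoxy-9-methyl-2,5-dioxo-11-[(1S)-2,6,6-trimethylcyclohex-2-en-1-yl]undeca-3,8-dienoate F1. LiN(SiMe3)2 (THF, −78 → 0 °C) then deprotonates its only enolisable methylene, and a Dieckmann condensation onto the ester carbonyl closes the same C2–C3 bond with loss of methoxide, returning to the route at 17 after acidification.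

2. Step 6. What may go wrong: the siloxyallyl cation may lose a proton from the doubly allylic C5 methylene instead of the methyl group, it may be captured by the chain alkene, or the diene may hydrolyse on handling. Fallback (all-anionic route): setting out from 8, alkylation of the lithium enolate of N-methoxy-N-methylacetamide (LiN(iPr)2, THF, −78 °C) should give the Weinreb amide (4E)-N-methoxy-N,5-dimethyl-7-[(1S)-2,6,6-trimethylcyclohex-2-en-1-yl]hept-4-enamide F2. 1-Methoxyvinyllithium (methyl vinyl ether, t-BuLi, THF, −78 → 0 °C) adds once to give the enone (6E)-2-methoxy-7-methyl-9-[(1S)-2,6,6-trimethylcyclohex-2-en-1-yl]nona-1,6-dien-3-one F3. Kinetic deprotonation of its only enolisable methylene with LiN(iPr)2 and trapping with TBSCl (THF–DMPU, −78 °C) returns to the route at 13, bypassing 11.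

3. Step 5. What may go wrong: proton transfer between product and enolate leading to dialkylation, or elimination and SN2′ attack on the allylic bromide. Fallback (acetoacetic-ester-type alkylation): setting out from 9, C-acylation with dimethyl carbonate (NaH, THF, reflux) gives the β-keto ester methyl 4,4-dimethoxy-3-oxopentanoate F4. Its potassium enolate (K2CO3, acetone, rt) is alkylated once by 8 to give methyl (4E)-2-(2,2-dimethoxypropanoyl)-5-methyl-7-[(1S)-2,6,6-trimethylcyclohex-2-en-1-yl]hept-4-enoate F5. Krapcho dealkoxycarbonylation (LiCl, wet DMSO, 140 °C) returns to the route at 11.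

Further compounds
F1 | step 7 | methyl (3E,8E)-4-methoxy-9-methyl-2,5-dioxo-11-[(1S)-2,6,6-trimethylcyclohex-2-en-1-yl]undeca-3,8-dienoate | COC(=O)C(=O)/C=C(OC)\C(=O)CC/C=C(\C)CC[C@@H]1C(C)=CCCC1(C)C
F2 | step 6 | (4E)-N-methoxy-N,5-dimethyl-7-[(1S)-2,6,6-trimethylcyclohex-2-en-1-yl]hept-4-enamide | CON(C)C(=O)CC/C=C(\C)CC[C@@H]1C(C)=CCCC1(C)C
F3 | step 6 | (6E)-2-methoxy-7-methyl-9-[(1S)-2,6,6-trimethylcyclohex-2-en-1-yl]nona-1,6-dien-3-one | C=C(OC)C(=O)CC/C=C(\C)CC[C@@H]1C(C)=CCCC1(C)C
F4 | step 5 | methyl 4,4-dimethoxy-3-oxopentanoate | COC(=O)CC(=O)C(C)(OC)OC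
F5 | step 5 | methyl (4E)-2-(2,2-dimethoxypropanoyl)-5-methyl-7-[(1S)-2,6,6-trimethylcyclohex-2-en-1-yl]hept-4-enoate | COC(=O)C(C/C=C(\C)CC[C@@H]1C(C)=CCCC1(C)C)C(=O)C(C)(OC)OC
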